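**Strategy.** The cyclohexene (C1′ quaternary, C2′ methine, C3′=C4′, C5′, C6′) is cut into a tiglyl unit (C2′–C3′–C4′) and a C5′–C6′–C1′ unit. The C1′–C2′ bond is allylic to C3′=C4′ and C1′ can carry a carboxyl (the first side-chain carbon), which is the retron of an ester-enolate Claisen shift; C4′ is then a latent carbinol carbon. One flask therefore joins tiglic aldehyde and a γ-zincio ester at C4′–C5′ enantioselectively, lets the alkoxide lactonise, and ring-contracts the lactone silyl ketene acetal by [3,3] shift, forming C1′–C2′ with chirality transfer. The chromene follows by asymmetric O-allylation and ring-closing metathesis.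

Key step: step 2

Remark: 1 is used as the racemate and 7 as both C3 epimers because that carbon is planarised in 8. The CIP descriptors of the ring carbons change with the C1′ substituent (1R,2S in 9–12, 5S,6S in 13, 1R,2R in 16, 1S,2R from 17 on) without any change in spatial arrangement.

Step 1
Reactants: 1 methyl 2-methylbut-3-enoate
Product: 4 (4-methoxy-3-methyl-4-oxobutyl)[(trimethylsilyl)methyl]zinc, via diethyl(4-methoxy-3-methyl-4-oxobutyl)borane 2 (not isolated), via ethyl(4-methoxy-3-methyl-4-oxobutyl)zinc 3 (not isolated)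
Conditions: Et2BH (from BH3·SMe2 + BEt3), Et2O, 0 °C → rt; Et2Zn (neat), 0 °C; then (Me3SiCH2)2Zn (0.5 equiv), BEt3 and Et2Zn removed in vacuo (25 °C, 10 mmHg); PhMe
Reagents that add atoms: diethylzinc, CC[Zn]CC; bis[(trimethylsilyl)methyl]zinc, C[Si](C)(C)C[Zn]C[Si](C)(C)C
Why: Anti-Markovnikov hydroboration of the monosubstituted alkene and boron–zinc exchange should give the primary ethyl(alkyl)zinc with the ester intact, and ligand redistribution with (Me3SiCH2)2Zn, driven by distilling off BEt3 and Et2Zn, should leave a salt-free mixed diorganozinc in which each zinc carries one ester-bearing alkyl group and one non-transferable silylmethyl group.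

Step 2
Reactants: 4 (4-methoxy-3-methyl-4-oxobutyl)[(trimethylsilyl)methyl]zinc; 5 (2E)-2-methylbut-2-enal
Product: 10 (1R,2S)-1,2,3-trimethylcyclohex-3-ene-1-carboxylic acid, via titanium alkoxide 6 (not isolated), via lactone 7 (not isolated), via silyl ketene acetal 8 (not isolated), via trimethylsilyl ester 9 (not isolated)
Conditions: (1R,2R)-1,2-bis(trifluoromethanesulfonamido)cyclohexane (8 mol%), Ti(OiPr)4 (0.6 equiv), PhMe, −20 °C; 60 °C; then THF, Me3SiCl/Et3N, LiN(iPr)2, −78 °C → rt; PhMe, 100 °C (THF distilled off); 1 M HCl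
Reagents that add atoms: none
Why: The titanium bis(sulfonamide) catalyst transfers the ester-bearing alkyl group of 4 (the silylmethyl group stays on zinc) to the Si face of 5 (C4′–C5′ bond, S carbinol); the titanium alkoxide 6 then closes onto its own methyl ester to lactone 7, and enolisation/silylation gives the cyclic ketene acetal 8, whose [3,3] shift forms C1′–C2′ as the C4′–O bond breaks. The closest known reaction types are the Ti(OiPr)4/bis(sulfonamide)-catalysed enantioselective addition of functionalised mixed (trimethylsilyl)methyl alkylzincs to enals and the Ireland–Claisen ring contraction of 6-alkenyl δ-lactone silyl enolates to cyclohexenecarboxylic acids; only their telescoping in one flask is new. The lactone closes by 6-exo-trig acyl substitution (titanium alkoxides catalyse transesterification), and the carbocycle by ring contraction through a boat-like, bicyclo[2.2.2]octane-type transition state, the only geometry the six-membered ketene acetal allows. C1′ and C2′ are set by 1,3-chirality transfer from the S carbinol carbon: the E alkene places the C2′ methyl cis to the new carboxyl and trans to the C1′ methyl, and the S centre fixes the absolute sense. The step needs high enantioselectivity in the zinc addition (catalyst control), transfer of the ester-bearing alkyl rather than the silylmethyl group, and bond formation only at the γ-carbon of the ester, which the saturated organozinc secures; the cis ring alkene is enforced because C5′ is tied into the lactone ring.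

Step 3
Reactants: 10 (1R,2S)-1,2,3-trimethylcyclohex-3-ene-1-carboxylic acid
Product: 11 [(1R,2S)-1,2,3-trimethylcyclohex-3-en-1-yl]methanol
Conditions: LiAlH4, Et2O, 0 °C → reflux
Reagents that add atoms: none
Why: Hydride reduction of the hindered acid to the neopentyl-type alcohol leaves both stereocentres and the alkene untouched.

Step 4
Reactants: 11 [(1R,2S)-1,2,3-trimethylcyclohex-3-en-1-yl]methanol
Product: 12 (1R,2S)-1,2,3-trimethylcyclohex-3-ene-1-carbaldehyde
Conditions: Dess–Martin periodinane, NaHCO3, CH2Cl2, 0 °C → rt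
Reagents that add atoms: none
Why: Dess–Martin oxidation stops at the aldehyde, whose quaternary α-carbon cannot epimerise.

Step 5
Reactants: 12 (1R,2S)-1,2,3-trimethylcyclohex-3-ene-1-carbaldehyde
Product: 13 (5S,6S)-5-ethenyl-1,5,6-trimethylcyclohex-1-ene
Conditions: Ph3PCH3Br, KOtBu, THF, 0 °C → rt
Reagents that add atoms: methyltriphenylphosphonium bromide, C[P+](c1ccccc1)(c1ccccc1)c1ccccc1.[Br-]
Why: Wittig methylenation of a non-enolisable aldehyde with the unhindered ylide should be clean.

Step 6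
Reactants: 14 but-2-yn-1-ol
Product: 15 (2Z)-3-iodobut-2-en-1-ol
Conditions: NaAlH2(OCH2CH2OMe)2, Et2O, 0 °C; then I2, THF, −78 °C
Reagents that add atoms: iodine, II
Why: Hydroalumination of the propargylic alkoxide delivers hydride to C2 and aluminium to C3 in a trans sense through a five-membered alkoxyaluminate, and iodinolysis with retention gives the Z vinyl iodide.

Step 7
Reactants: 13 (5S,6S)-5-ethenyl-1,5,6-trimethylcyclohex-1-ene; 15 (2Z)-3-iodobut-2-en-1-ol
Product: 17 (2Z)-3-methyl-5-[(1S,2R)-1,2,3-trimethylcyclohex-3-en-1-yl]pent-2-en-1-ol, via alkylborane 16 (not isolated)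
Conditions: 9-BBN, THF, 0 °C → rt; then 15, PdCl2(dppf) (5 mol%), K3PO4 (3 M aq.), DMF, rt
Reagents that add atoms: none
Why: 9-BBN hydroborates only the monosubstituted alkene (anti-Markovnikov), and B-alkyl Suzuki–Miyaura coupling with the vinyl iodide proceeds with retention of the Z geometry and tolerates the free hydroxyl.

Step 8
Reactants: 17 (2Z)-3-methyl-5-[(1S,2R)-1,2,3-trimethylcyclohex-3-en-1-yl]pent-2-en-1-ol
Product: 18 methyl (2Z)-3-methyl-5-[(1S,2R)-1,2,3-trimethylcyclohex-3-en-1-yl]pent-2-en-1-yl carbonate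
Conditions: ClCO2Me, pyridine, CH2Cl2, 0 °C
Reagents that add atoms: methyl chloroformate, COC(=O)Cl
Why: O-acylation of the primary allylic alcohol gives the carbonate needed as a self-activating leaving group for the allylic substitution.

Step 9
Reactants: 19 2-hydroxy-4,5-dimethoxybenzaldehyde
Product: 20 4,5-dimethoxy-2-(methoxymethoxy)benzaldehyde
Conditions: MeOCH2Cl, iPr2NEt, CH2Cl2, 0 °C → rt
Reagents that add atoms: chloromethyl methyl ether, COCCl
Why: O-alkylation masks the oxygen that later becomes the C8 carbonyl as a base- and oxidant-stable acetal.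

Step 10
Reactants: 20 4,5-dimethoxy-2-(methoxymethoxy)benzaldehyde
Product: 22 4,5-dimethoxy-2-(methoxymethoxy)phenol, via aryl formate 21 (not isolated)
Conditions: mCPBA, NaHCO3, CH2Cl2, 0 °C → rt; then K2CO3 (cat.), MeOH, 0 °C
Reagents that add atoms: 3-chloroperbenzoic acid, OOC(=O)c1cccc(Cl)c1
Why: Baeyer–Villiger (Dakin-type) oxidation with migration of the electron-rich aryl group gives the formate, which is methanolysed to the phenol.

Step 11
Reactants: 22 4,5-dimethoxy-2-(methoxymethoxy)phenol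
Product: 23 2-hydroxy-5,6-dimethoxy-3-(methoxymethoxy)benzaldehyde
Conditions: MgCl2, Et3N, (CH2O)n, MeCN, reflux
Reagents that add atoms: paraformaldehyde (formaldehyde unit), C=O
Why: Magnesium phenoxide-directed ortho-formylation can only occur at the single free ortho position.

Step 12
Reactants: 18 methyl (2Z)-3-methyl-5-[(1S,2R)-1,2,3-trimethylcyclohex-3-en-1-yl]pent-2-en-1-yl carbonate; 23 2-hydroxy-5,6-dimethoxy-3-(methoxymethoxy)benzaldehyde
Product: 24 5,6-dimethoxy-3-(methoxymethoxy)-2-({(3S)-3-methyl-5-[(1S,2R)-1,2,3-trimethylcyclohex-3-en-1-yl]pent-1-en-3-yl}oxy)benzaldehyde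
Conditions: Pd2(dba)3·CHCl3 (2 mol%), (1R,2R)-N,N′-bis[2-(diphenylphosphino)benzoyl]cyclohexane-1,2-diamine (6 mol%), CH2Cl2, rt
Reagents that add atoms: none
Why: Tsuji–Trost asymmetric allylic O-alkylation: zerovalent palladium ionises the carbonate and the phenoxide attacks the more substituted allyl terminus inside the chiral pocket, so the S tertiary ether centre should be set by the ligand (catalyst control, chosen on the usual working model for Z trisubstituted allyl carbonates).

Step 13
Reactants: 24 5,6-dimethoxy-3-(methoxymethoxy)-2-({(3S)-3-methyl-5-[(1S,2R)-1,2,3-trimethylcyclohex-3-en-1-yl]pent-1-en-3-yl}oxy)benzaldehyde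
Product: 25 2-ethenyl-3,4-dimethoxy-6-(methoxymethoxy)-1-({(3S)-3-methyl-5-[(1S,2R)-1,2,3-trimethylcyclohex-3-en-1-yl]pent-1-en-3-yl}oxy)benzene
Conditions: Ph3PCH3Br, KOtBu, THF, 0 °C → rt
Reagents that add atoms: methyltriphenylphosphonium bromide, C[P+](c1ccccc1)(c1ccccc1)c1ccccc1.[Br-]
Why: Wittig methylenation of the aryl aldehyde gives the styrene partner; the tertiary ether and the acetal are inert to the ylide.

Step 14
Reactants: 25 2-ethenyl-3,4-dimethoxy-6-(methoxymethoxy)-1-({(3S)-3-methyl-5-[(1S,2R)-1,2,3-trimethylcyclohex-3-en-1-yl]pent-1-en-3-yl}oxy)benzene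
Product: 26 (2S)-5,6-dimethoxy-8-(methoxymethoxy)-2-methyl-2-{2-[(1S,2R)-1,2,3-trimethylcyclohex-3-en-1-yl]ethyl}-2H-chromene
Conditions: second-generation Grubbs catalyst RuCl2(=CHPh)(H2IMes)(PCy3) (5 mol%), CH2Cl2, 40 °C
Reagents that add atoms: none
Why: Ring-closing metathesis of the two monosubstituted alkenes forms the six-membered pyran with a cis C3=C4 bond; the hindered trisubstituted ring alkene does not take part and the stereocentre is not touched.

Step 15
Reactants: 26 (2S)-5,6-dimethoxy-8-(methoxymethoxy)-2-methyl-2-{2-[(1S,2R)-1,2,3-trimethylcyclohex-3-en-1-yl]ethyl}-2H-chromene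
Product: 28 (2S)-5,6-dimethoxy-2-methyl-2-{2-[(1S,2R)-1,2,3-trimethylcyclohex-3-en-1-yl]ethyl}-2H-chromen-8-ol, via aryl silyl ether 27 (not isolated)
Conditions: Me3SiOTf, 2,2′-bipyridyl, CH2Cl2, 0 °C; then H2O, rt
Reagents that add atoms: none
Why: The buffered silyl triflate/bipyridyl system converts the aryl methoxymethyl ether into the aryl silyl ether, which water cleaves, so the acid-sensitive electron-rich chromene never meets a free Brønsted acid.

Step 16
Reactants: 28 (2S)-5,6-dimethoxy-2-methyl-2-{2-[(1S,2R)-1,2,3-trimethylcyclohex-3-en-1-yl]ethyl}-2H-chromen-8-ol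
Product: 29 (2S)-6-methoxy-2-methyl-2-{2-[(1S,2R)-1,2,3-trimethylcyclohex-3-en-1-yl]ethyl}-2H-chromene-5,8-dione
Conditions: PhI(OAc)2, MeCN/H2O (2:1), 0 °C
Reagents that add atoms: water, O
Why: Hypervalent-iodine oxidation of a para-methoxyphenol: the free C8 hydroxyl directs the oxidation, water adds at C5 and methanol is lost, so only the 5,8-quinone with the C6 methoxy group retained can form.

**Compound list**

1 | methyl 2-methylbut-3-enoate (racemic) | C=CC(C)C(=O)OC | starting material
2 | diethyl(4-methoxy-3-methyl-4-oxobutyl)borane | CCB(CC)CCC(C)C(=O)OC | intermediate (not isolated)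
3 | ethyl(4-methoxy-3-methyl-4-oxobutyl)zinc | CC[Zn]CCC(C)C(=O)OC | intermediate (not isolated)
4 | (4-methoxy-3-methyl-4-oxobutyl)[(trimethylsilyl)methyl]zinc | COC(=O)C(C)CC[Zn]C[Si](C)(C)C | intermediate
5 | (2E)-2-methylbut-2-enal | C/C=C(\C)C=O | starting material
6 | tri(propan-2-yloxy)titanium alkoxide of methyl (5S,6E)-5-hydroxy-2,6-dimethyloct-6-enoate | C/C=C(\C)[C@@H](O[Ti](OC(C)C)(OC(C)C)OC(C)C)CCC(C)C(=O)OC | intermediate (not isolated)
7 | (6S)-6-[(2E)-but-2-en-2-yl]-3-methyloxan-2-one (both C3 epimers) | C/C=C(\C)[C@@H]1CCC(C)C(=O)O1 | intermediate (not isolated)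
8 | {[(2S)-2-[(2E)-but-2-en-2-yl]-5-methyl-3,4-dihydro-2H-pyran-6-yl]oxy}(trimethyl)silane | C/C=C(\C)[C@@H]1CCC(C)=C(O[Si](C)(C)C)O1 | intermediate (not isolated)
9 | trimethylsilyl (1R,2S)-1,2,3-trimethylcyclohex-3-ene-1-carboxylate | C[Si](C)(C)OC(=O)[C@]1(C)CCC=C(C)[C@@H]1C | intermediate (not isolated)
10 | (1R,2S)-1,2,3-trimethylcyclohex-3-ene-1-carboxylic acid | OC(=O)[C@]1(C)CCC=C(C)[C@@H]1C | intermediate
11 | [(1R,2S)-1,2,3-trimethylcyclohex-3-en-1-yl]methanol | OC[C@]1(C)CCC=C(C)[C@@H]1C | intermediate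
12 | (1R,2S)-1,2,3-trimethylcyclohex-3-ene-1-carbaldehyde | O=C[C@]1(C)CCC=C(C)[C@@H]1C | intermediate
13 | (5S,6S)-5-ethenyl-1,5,6-trimethylcyclohex-1-ene | C=C[C@]1(C)CCC=C(C)[C@@H]1C | intermediate
14 | but-2-yn-1-ol | CC#CCO | starting material
15 | (2Z)-3-iodobut-2-en-1-ol | OC/C=C(C)\I | intermediate
16 | 9-{2-[(1R,2R)-1,2,3-trimethylcyclohex-3-en-1-yl]ethyl}-9-borabicyclo[3.3.1]nonane | B1(CC[C@]2(C)CCC=C(C)[C@@H]2C)C2CCCC1CCC2 | intermediate (not isolated)
17 | (2Z)-3-methyl-5-[(1S,2R)-1,2,3-trimethylcyclohex-3-en-1-yl]pent-2-en-1-ol | OC/C=C(C)\CC[C@]1(C)CCC=C(C)[C@@H]1C | intermediate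
18 | methyl (2Z)-3-methyl-5-[(1S,2R)-1,2,3-trimethylcyclohex-3-en-1-yl]pent-2-en-1-yl carbonate | COC(=O)OC/C=C(C)\CC[C@]1(C)CCC=C(C)[C@@H]1C | intermediate
19 | 2-hydroxy-4,5-dimethoxybenzaldehyde | COc1cc(O)c(C=O)cc1OC | starting material
20 | 4,5-dimethoxy-2-(methoxymethoxy)benzaldehyde | COCOc1cc(OC)c(OC)cc1C=O | intermediate
21 | 4,5-dimethoxy-2-(methoxymethoxy)phenyl formate | COCOc1cc(OC)c(OC)cc1OC=O | intermediate (not isolated)
22 | 4,5-dimethoxy-2-(methoxymethoxy)phenol | COCOc1cc(OC)c(OC)cc1O | intermediate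
23 | 2-hydroxy-5,6-dimethoxy-3-(methoxymethoxy)benzaldehyde | COCOc1cc(OC)c(OC)c(C=O)c1O | intermediate
24 | 5,6-dimethoxy-3-(methoxymethoxy)-2-({(3S)-3-methyl-5-[(1S,2R)-1,2,3-trimethylcyclohex-3-en-1-yl]pent-1-en-3-yl}oxy)benzaldehyde | C=C[C@](C)(CC[C@]1(C)CCC=C(C)[C@@H]1C)Oc1c(C=O)c(OC)c(OC)cc1OCOC | intermediate
25 | 2-ethenyl-3,4-dimethoxy-6-(methoxymethoxy)-1-({(3S)-3-methyl-5-[(1S,2R)-1,2,3-trimethylcyclohex-3-en-1-yl]pent-1-en-3-yl}oxy)benzene | C=C[C@](C)(CC[C@]1(C)CCC=C(C)[C@@H]1C)Oc1c(C=C)c(OC)c(OC)cc1OCOC | intermediate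
26 | (2S)-5,6-dimethoxy-8-(methoxymethoxy)-2-methyl-2-{2-[(1S,2R)-1,2,3-trimethylcyclohex-3-en-1-yl]ethyl}-2H-chromene | COCOc1cc(OC)c(OC)c2C=C[C@](C)(CC[C@]3(C)CCC=C(C)[C@@H]3C)Oc12 | intermediate
27 | {[(2S)-5,6-dimethoxy-2-methyl-2-{2-[(1S,2R)-1,2,3-trimethylcyclohex-3-en-1-yl]ethyl}-2H-chromen-8-yl]oxy}(trimethyl)silane | C[Si](C)(C)Oc1cc(OC)c(OC)c2C=C[C@](C)(CC[C@]3(C)CCC=C(C)[C@@H]3C)Oc12 | intermediate (not isolated)
28 | (2S)-5,6-dimethoxy-2-methyl-2-{2-[(1S,2R)-1,2,3-trimethylcyclohex-3-en-1-yl]ethyl}-2H-chromen-8-ol | Oc1cc(OC)c(OC)c2C=C[C@](C)(CC[C@]3(C)CCC=C(C)[C@@H]3C)Oc12 | intermediate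
29 | (2S)-6-methoxy-2-methyl-2-{2-[(1S,2R)-1,2,3-trimethylcyclohex-3-en-1-yl]ethyl}-2H-chromene-5,8-dione | COC1=CC(=O)C2=C(C=C[C@](C)(CC[C@]3(C)CCC=C(C)[C@@H]3C)O2)C1=O | target

**Step count and risks**

Total steps: 16. Longest linear sequence: 12 (steps 1, 2, 3, 4, 5, 7, 8, 12, 13, 14, 15, 16).

The three steps most likely to fail:

Step 2. The titanium alkoxide may lactonise incompletely, the metal alkoxides and the ester of the excess zinc reagent may consume base and silyl chloride, Lewis-acidic titanium residues may ionise the allylic lactone, and the enantioselectivity of the alkyl transfer may fall with the ester-bearing zinc reagent. The fallback sets out from 5 and comes back at 10, building the two bonds in separate operations. Asymmetric allylboration of 5 with B-allyldiisopinocampheylborane (the enantiomer that adds to the Si face, from (+)-α-pinene) should give (4S,5E)-5-methylhepta-1,5-dien-4-ol F1. Acylation with methacryloyl chloride (Et3N, DMAP) should give (4S,5E)-5-methylhepta-1,5-dien-4-yl 2-methylprop-2-enoate F2. Ring-closing metathesis with the second-generation Grubbs catalyst should give (6S)-6-[(2E)-but-2-en-2-yl]-3-methyl-5,6-dihydro-2H-pyran-2-one F3. Conjugate reduction with LiBH(sBu)3 and trapping of the lactone enolate with Me3SiCl should give 8, which rearranges to 9 on warming and is hydrolysed to 10.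

Step 12. The phenol is flanked by two ortho substituents, so attack at the tertiary allyl terminus may be slow and the linear ether or low facial selectivity may result. The fallback sets out from 18 and 22 and comes back at 26, using the less hindered phenol and closing the pyran ring by C–C bond formation. The same palladium/ligand system with 22 should give 4,5-dimethoxy-2-(methoxymethoxy)-1-({(3S)-3-methyl-5-[(1S,2R)-1,2,3-trimethylcyclohex-3-en-1-yl]pent-1-en-3-yl}oxy)benzene F4. Hydroboration with 9-BBN and oxidation (NaOH, H2O2) should give (3S)-3-[4,5-dimethoxy-2-(methoxymethoxy)phenoxy]-3-methyl-5-[(1S,2R)-1,2,3-trimethylcyclohex-3-en-1-yl]pentan-1-ol F5. Dess–Martin oxidation should give (3S)-3-[4,5-dimethoxy-2-(methoxymethoxy)phenoxy]-3-methyl-5-[(1S,2R)-1,2,3-trimethylcyclohex-3-en-1-yl]pentanal F6. Mild acid (pyridinium p-toluenesulfonate, toluene, 80 °C) should effect intramolecular Friedel–Crafts hydroxyalkylation at the free ortho position and dehydration to 26.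

Step 7. Transmetalation of the alkylborane may be slow next to the quaternary centre, leaving room for protodeboronation or β-hydride elimination. The fallback sets out from 13 and comes back at 17, using an organozinc instead of the borane. Hydroboration of 13 with 9-BBN and iodinolysis (I2, NaOMe) should give (5S,6R)-5-(2-iodoethyl)-1,5,6-trimethylcyclohex-1-ene F7. Zinc insertion (Zn dust, LiCl, THF) should give iodo{2-[(1S,2R)-1,2,3-trimethylcyclohex-3-en-1-yl]ethyl}zinc F8. Negishi coupling of excess F8 with 15 (Pd(OAc)2, 2-dicyclohexylphosphino-2′,6′-dimethoxybiphenyl, THF) should give 17 with retention of the Z geometry.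

Further compounds
F1 | step 2 | (4S,5E)-5-methylhepta-1,5-dien-4-ol | C/C=C(\C)[C@@H](O)CC=C
F2 | step 2 | (4S,5E)-5-methylhepta-1,5-dien-4-yl 2-methylprop-2-enoate | C/C=C(\C)[C@@H](OC(=O)C(C)=C)CC=C
F3 | step 2 | (6S)-6-[(2E)-but-2-en-2-yl]-3-methyl-5,6-dihydro-2H-pyran-2-one | C/C=C(\C)[C@@H]1CC=C(C)C(=O)O1
F4 | step 12 | 4,5-dimethoxy-2-(methoxymethoxy)-1-({(3S)-3-methyl-5-[(1S,2R)-1,2,3-trimethylcyclohex-3-en-1-yl]pent-1-en-3-yl}oxy)benzene | C=C[C@](C)(CC[C@]1(C)CCC=C(C)[C@@H]1C)Oc1cc(OC)c(OC)cc1OCOC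
F5 | step 12 | (3S)-3-[4,5-dimethoxy-2-(methoxymethoxy)phenoxy]-3-methyl-5-[(1S,2R)-1,2,3-trimethylcyclohex-3-en-1-yl]pentan-1-ol | OCC[C@](C)(CC[C@]1(C)CCC=C(C)[C@@H]1C)Oc1cc(OC)c(OC)cc1OCOC
F6 | step 12 | (3S)-3-[4,5-dimethoxy-2-(methoxymethoxy)phenoxy]-3-methyl-5-[(1S,2R)-1,2,3-trimethylcyclohex-3-en-1-yl]pentanal | O=CC[C@](C)(CC[C@]1(C)CCC=C(C)[C@@H]1C)Oc1cc(OC)c(OC)cc1OCOC
F7 | step 7 | (5S,6R)-5-(2-iodoethyl)-1,5,6-trimethylcyclohex-1-ene | ICC[C@]1(C)CCC=C(C)[C@@H]1C
F8 | step 7 | iodo{2-[(1S,2R)-1,2,3-trimethylcyclohex-3-en-1-yl]ethyl}zinc | I[Zn]CC[C@]1(C)CCC=C(C)[C@@H]1C
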